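The numbers belong to no real substance, and the outcome is calculated.

If you want triple product from these flasks, keep books on the reagent before anything else.

    starting material + reagent → single product (k1 = 0.0994 L mol⁻¹ min⁻¹)
    reagent + single product → double product (k2 = 0.272 L mol⁻¹ min⁻¹)
    reagent + double product → triple product (k3 = 0.00900 L mol⁻¹ min⁻¹)
    reagent + triple product → tetra adduct (k4 = 0.0682 L mol⁻¹ min⁻¹)
    starting material + double product → side product (k5 = 0.00770 L mol⁻¹ min⁻¹)

| setting | violet | ochre | red | teal |
|---|---|---|---|---|
| starting material | 0.40 M | 0.50 M | 0.80 M | 1.2 M |
| reagent | 0.432 M | 0.432 M | 0.432 M | 0.432 M |
| time | 15 h | 15 h | 15 h | 15 h |

- percentages count the starting material that a species holds: one side product counts as two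
- "hardly changes" means that all values lie within two and a half points (for a concentration: within two and a half percent of the largest)
- run time (violet): 15 h

* [triple product] at the end for violet, ochre, red, teal, in this order
* how that number moves from the first to the last of them (rises, then falls / hardly changes / rises all the way / falls all the way / falls, then rises)

Full conversion to tetra adduct takes four reagent per starting material, and the charge offers 1.08 in violet and 0.360 in teal, so the reagent is the limiting reagent and you can follow where it goes. The first entry is single product. I leave out the steps to triple product, tetra adduct and side product here, since their constants are less than the first. The two remaining steps both carry [reagent], so it cancels: single product gains with k1[starting material] and loses with k2[single product]. Their ratio, the selectivity factor, is 2.74. Single product therefore peaks when [single product]/[starting material] equals its inverse, at 20.5% of the charge. This is the single-product ceiling, the highest share of charged starting material that single product reaches in this two-step race.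

The second entry follows from it. As a rough entry I book single product at the ceiling, and the remaining reagent pays two per double product, which gives 0.175 M in violet and 0.0932 M in teal. These entries leave 0.143 M of starting material in violet and 0.861 M in teal. The third entry is the leak. As the last reagent goes, the step to triple product runs at k3[double product] against k1[starting material], which on these rough entries is 11.1% in violet and 0.980% in teal, far less in teal than in violet. My books close there: I commit to a row that falls from violet to teal, and to no numbers.

The forecast goes further, with 0.0054 M, 0.0037 M, 0.0019 M and 0.001 M, and its shape is: falls all the way. Its ground is “More starting material exhausts the reagent earlier, so the value falls throughout.”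

The flasks give 0.00532 M, 0.00378 M, 0.00187 M and 0.00101 M, and the shape is: falls all the way. The forecast is right on the row and on the shape.

In violet, half the turnover of the step to double product is done by 0.331 h, much sooner than half that of the side step at 5.00 h. Violet's reagent stands at 0% by 7.50 h, and its triple product reads 1.33% then and 1.33% at 15.0 h, while side product climbs from 28.4% to 42.4%. The ceiling of 20.5% stands above violet's single product, which ends at 17.3%, and close to red's, which ends at 19.9%.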